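**Plan**

- Retrosynthesis, first cut: the ArCH2–Ar bond between the benzylic carbon of ring B and the ring A carbon that lies between OH and CH3 (Friedel–Crafts). This leaves two copies of one monomer, the catechol dimethyl ether and the benzylic alcohol made from it.
- Second cut, in the monomer's cyclopentane (C1' quaternary benzylic carbon, C2' the CMe2 carbon, then C3', C4', C5'): bonds C3'–C4' and C1'–C5'. This removes the C4'–C5' unit as vinyllithium and leaves a tertiary benzylic boronic ester that carries a neopentyl iodide.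
- Enabling feature: C1' bears aryl, methyl and C2' and no hydrogen, so it can sit on boron as a configurationally fixed centre, and C3' is 1,3 to it across C2'. A vinyl group on that boron is then placed so that a radical at C3' closes on the vinyl terminus (C4') and the 1,2-shift of C1' from boron to the inner vinyl carbon (C5') completes the five-membered ring.
- Forward order: aryl bromide → Heck enoate → Cu-catalysed enantioselective β-borylation → gem-dimethylation, reduction, iodination → annulation (cyclopentane) → protodeboronation → benzylic oxidation of one portion → Friedel–Crafts union → demethylation.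
- Stereochemistry: both (S) quaternary centres come from the single ligand-controlled conjugate borylation (step 4); the C–B centre is carried into the ring with retention in step 8.

Key step: step 8

Remark: the ligand enantiomer in step 4 is taken to be the one that gives the (R)-boronate (to be confirmed on the product of that step), and CH2=CHLi is used as a separately prepared, titrated solution.

**Route**

Step 1
Reactants: 1 2-methoxy-4-methylphenol (creosol)
Product: 2 2-bromo-6-methoxy-4-methylphenol
Conditions: Br2 (1.0 equiv), CH2Cl2, 0 °C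
Reagents that add atoms: bromine, BrBr
Why: Electrophilic aromatic bromination; the free OH directs to its only open ortho position because the para position is blocked by methyl.

Step 2
Reactants: 2 2-bromo-6-methoxy-4-methylphenol
Product: 3 1-bromo-2,3-dimethoxy-5-methylbenzene
Conditions: MeI, K2CO3, acetone, reflux
Reagents that add atoms: iodomethane, CI
Why: Williamson O-methylation of the phenoxide.

Step 3
Reactants: 3 1-bromo-2,3-dimethoxy-5-methylbenzene; 4 ethyl (E)-but-2-enoate (ethyl crotonate)
Product: 5 ethyl (E)-3-(2,3-dimethoxy-5-methylphenyl)but-2-enoate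
Conditions: Pd2(dba)3 (zerovalent palladium, 1.5 mol%), P(t-Bu)3, Cy2NMe, dioxane, 100 °C; chromatographic removal of any (Z) or deconjugated isomer
Reagents that add atoms: none
Why: Heck reaction of an electron-rich ortho-substituted aryl bromide with a bulky electron-rich phosphine; syn carbopalladation at the β-carbon of the (E)-crotonate and syn β-hydride elimination should give the (E)-trisubstituted enoate.

Step 4
Reactants: 5 ethyl (E)-3-(2,3-dimethoxy-5-methylphenyl)but-2-enoate
Product: 6 ethyl (3R)-3-(2,3-dimethoxy-5-methylphenyl)-3-(4,4,5,5-tetramethyl-1,3,2-dioxaborolan-2-yl)butanoate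
Conditions: CuCl (5 mol%), NaOt-Bu (10 mol%), chiral ferrocenyl bisphosphine of the Josiphos type (enantiomer that gives the (R) product), B2pin2, MeOH (2 equiv), THF, rt
Reagents that add atoms: bis(pinacolato)diboron, CC1(C)OB(B2OC(C)(C)C(C)(C)O2)OC1(C)C
Why: Cu-catalysed enantioselective conjugate borylation of a β,β-disubstituted enoate (a monovalent copper boryl adds to the β-carbon, MeOH protonates the copper enolate); ligand-controlled face selectivity on the geometrically pure (E)-alkene sets the tertiary C–B stereocentre, the only stereo-defining event of the route.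

Step 5
Reactants: 6 ethyl (3R)-3-(2,3-dimethoxy-5-methylphenyl)-3-(4,4,5,5-tetramethyl-1,3,2-dioxaborolan-2-yl)butanoate
Product: 8 ethyl (3S)-3-(2,3-dimethoxy-5-methylphenyl)-2,2-dimethyl-3-(4,4,5,5-tetramethyl-1,3,2-dioxaborolan-2-yl)butanoate, via monomethyl ester 7 (not isolated)
Conditions: LiN(i-Pr)2 (LDA, 1.3 equiv), THF/DMPU, −78 °C, then MeI; recool, LiN(i-Pr)2 (1.5 equiv), −78 → −30 °C, then MeI (excess), → 0 °C
Reagents that add atoms: iodomethane, CI
Why: Two successive ester enolate C-alkylations, a reaction type known for β-boryl esters; MeI is small enough to build the quaternary carbon next to the existing one, and the C–B centre has no acidic hydrogen and is not touched (the descriptor changes from R to S only through the priority rules).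

Step 6
Reactants: 8 ethyl (3S)-3-(2,3-dimethoxy-5-methylphenyl)-2,2-dimethyl-3-(4,4,5,5-tetramethyl-1,3,2-dioxaborolan-2-yl)butanoate
Product: 9 (3R)-3-(2,3-dimethoxy-5-methylphenyl)-2,2-dimethyl-3-(4,4,5,5-tetramethyl-1,3,2-dioxaborolan-2-yl)butan-1-ol
Conditions: i-Bu2AlH (DIBAL-H, 3 equiv), CH2Cl2, −78 → 0 °C; aqueous potassium sodium tartrate (KNaC4H4O6)
Reagents that add atoms: none
Why: Hydride reduction of the hindered ester to the neopentyl alcohol; i-Bu2AlH leaves the pinacol boronic ester intact, whereas LiAlH4 would attack boron.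

Step 7
Reactants: 9 (3R)-3-(2,3-dimethoxy-5-methylphenyl)-2,2-dimethyl-3-(4,4,5,5-tetramethyl-1,3,2-dioxaborolan-2-yl)butan-1-ol
Product: 10 2-[(2S)-2-(2,3-dimethoxy-5-methylphenyl)-4-iodo-3,3-dimethylbutan-2-yl]-4,4,5,5-tetramethyl-1,3,2-dioxaborolane
Conditions: PPh3, I2, imidazole, toluene, 80 °C
Reagents that add atoms: iodine, II
Why: Appel-type iodination; SN2 displacement of the alkoxyphosphonium by iodide is known to work on neopentyl carbinols on heating, and the neutral boronic ester is inert.

Step 8
Reactants: 10 2-[(2S)-2-(2,3-dimethoxy-5-methylphenyl)-4-iodo-3,3-dimethylbutan-2-yl]-4,4,5,5-tetramethyl-1,3,2-dioxaborolane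
Product: 12 2-[(2S)-2-(2,3-dimethoxy-5-methylphenyl)-2,3,3-trimethylcyclopentyl]-4,4,5,5-tetramethyl-1,3,2-dioxaborolane (both epimers at the boron-bearing carbon), via lithium vinyl boronate complex 11 (not isolated)
Conditions: CH2=CHLi (1.05 equiv), THF, −78 °C, 20 min; then fac-Ir(ppy)3 (1 mol%), 450 nm LED, degassed, −78 → −40 °C
Reagents that add atoms: vinyllithium, [Li]C=C
Why: Proposed new method: vinyllithium adds to boron of 10 to give the vinyl boronate complex 11; the photoexcited trivalent iridium catalyst reduces the neopentyl C–I bond to a primary radical, which adds to the terminal vinyl carbon in a 6-endo-trig closure of a boron-containing six-membered ring (first new bond, CH2–CH2); the α-boryl radical is then oxidised by tetravalent iridium and the benzylic quaternary carbon migrates from boron to that carbon in a ring-contracting 1,2-metallate shift (second new bond), which turns the boracyclohexane into the all-carbon cyclopentane with Bpin exocyclic. The closest known reaction types are the intermolecular radical-polar crossover alkylation of vinyl boronate complexes with alkyl iodides and the ring-contracting 1,2-metallate rearrangement of cyclic alkenyl boronate complexes; what is new is that the radical is tethered to the migrating group, so both ring bonds form in one cascade. The quaternary stereocentre is transferred, not created: 1,2-migration from boron to carbon is stereoretentive at the migrating carbon, so its configuration is that of the C–B centre from step 4, and the new boron-bearing carbon forms without control, which does not matter because it becomes CH2 in step 9. The step needs 6-endo over 5-exo attack, which the long C–B bonds, the bulky tetracoordinate boron on the inner vinyl carbon and the stabilised α-boryl radical should favour (as in 4-sila-5-hexenyl radicals). It also needs the radical path to outrun polar 1,3-elimination of the γ-iodo boronate complex to a cyclopropane, which low temperature and fast photoinitiation are meant to secure.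

Step 9
Reactants: 12 2-[(2S)-2-(2,3-dimethoxy-5-methylphenyl)-2,3,3-trimethylcyclopentyl]-4,4,5,5-tetramethyl-1,3,2-dioxaborolane
Product: 14 1,2-dimethoxy-5-methyl-3-[(1S)-1,2,2-trimethylcyclopentyl]benzene, via lithium phenyl boronate complex 13 (not isolated)
Conditions: PhLi (1.1 equiv), Et2O, 0 °C; then MeOH/acetone (1:1), [Ir(dF(CF3)ppy)2(dtbbpy)]PF6 (1 mol%), PhSH (catalytic), blue LED, rt
Reagents that add atoms: none
Why: Photoredox protodeboronation: the aryl boronate complex is oxidised by the excited trivalent iridium photocatalyst to a secondary alkyl radical, which takes hydrogen from the thiol; this removes the helper boron together with the only uncontrolled carbon and leaves the quaternary centre untouched.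

Step 10
Reactants: 14 1,2-dimethoxy-5-methyl-3-[(1S)-1,2,2-trimethylcyclopentyl]benzene (one portion)
Product: 15 3,4-dimethoxy-5-[(1S)-1,2,2-trimethylcyclopentyl]benzaldehyde
Conditions: K2S2O8 (2.5 equiv), CuSO4·5H2O (20 mol%), MeCN/H2O (1:1), 75 °C
Reagents that add atoms: water, O
Why: Persulfate–copper oxidation of a methyl group para to methoxy (arene radical cation, benzyl radical, benzyl cation, capture by water, second oxidation); this methyl holds the only benzylic C–H bonds of 14, since the other benzylic carbon is quaternary.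

Step 11
Reactants: 15 3,4-dimethoxy-5-[(1S)-1,2,2-trimethylcyclopentyl]benzaldehyde
Product: 16 {3,4-dimethoxy-5-[(1S)-1,2,2-trimethylcyclopentyl]phenyl}methanol
Conditions: NaBH4, MeOH, 0 °C
Reagents that add atoms: none
Why: Borohydride reduction of the aldehyde to the benzylic alcohol.

Step 12
Reactants: 14 1,2-dimethoxy-5-methyl-3-[(1S)-1,2,2-trimethylcyclopentyl]benzene (3 equiv, excess to be recovered); 16 {3,4-dimethoxy-5-[(1S)-1,2,2-trimethylcyclopentyl]phenyl}methanol
Product: 17 1,2-dimethoxy-3-({3,4-dimethoxy-5-[(1S)-1,2,2-trimethylcyclopentyl]phenyl}methyl)-4-methyl-6-[(1S)-1,2,2-trimethylcyclopentyl]benzene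
Conditions: Sc(OTf)3 (5 mol%), CH2Cl2/HFIP, 0 °C → rt, slow addition of 16 to 14
Reagents that add atoms: none
Why: Friedel–Crafts benzylation with loss of water: the para-methoxybenzylic alcohol ionises under mild Lewis acid and the cation should attack 14 at C6 (ortho to OMe, between OMe and methyl), the only open position not shielded by the quaternary cyclopentyl group; excess 14 and slow addition are meant to suppress self-condensation of 16.

Step 13
Reactants: 17 1,2-dimethoxy-3-({3,4-dimethoxy-5-[(1S)-1,2,2-trimethylcyclopentyl]phenyl}methyl)-4-methyl-6-[(1S)-1,2,2-trimethylcyclopentyl]benzene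
Product: 18 3-({3,4-dihydroxy-5-[(1S)-1,2,2-trimethylcyclopentyl]phenyl}methyl)-4-methyl-6-[(1S)-1,2,2-trimethylcyclopentyl]benzene-1,2-diol (CNP0137546.1)
Conditions: BBr3 (8 equiv), CH2Cl2, −78 °C → rt; then H2O; work-up under argon
Reagents that add atoms: none
Why: Lewis-acid cleavage of the four aryl methyl ethers; the quaternary benzylic centres and the diarylmethane carry nothing that BBr3 can ionise, so no stereocentre is touched.

**Compound list**

1 | 2-methoxy-4-methylphenol (creosol) | Cc1ccc(O)c(OC)c1 | starting material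
2 | 2-bromo-6-methoxy-4-methylphenol | Cc1cc(Br)c(O)c(OC)c1 | intermediate
3 | 1-bromo-2,3-dimethoxy-5-methylbenzene | Cc1cc(Br)c(OC)c(OC)c1 | intermediate
4 | ethyl (E)-but-2-enoate | CCOC(=O)/C=C/C | starting material
5 | ethyl (E)-3-(2,3-dimethoxy-5-methylphenyl)but-2-enoate | CCOC(=O)/C=C(\C)c1cc(C)cc(OC)c1OC | intermediate
6 | ethyl (3R)-3-(2,3-dimethoxy-5-methylphenyl)-3-(4,4,5,5-tetramethyl-1,3,2-dioxaborolan-2-yl)butanoate | COc1cc(C)cc([C@@](CC(=O)OCC)(C)B2OC(C)(C)C(C)(C)O2)c1OC | intermediate
7 | ethyl (3R)-3-(2,3-dimethoxy-5-methylphenyl)-2-methyl-3-(4,4,5,5-tetramethyl-1,3,2-dioxaborolan-2-yl)butanoate (both C2 epimers, not isolated) | COc1cc(C)cc([C@@](C(C)C(=O)OCC)(C)B2OC(C)(C)C(C)(C)O2)c1OC | intermediate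
8 | ethyl (3S)-3-(2,3-dimethoxy-5-methylphenyl)-2,2-dimethyl-3-(4,4,5,5-tetramethyl-1,3,2-dioxaborolan-2-yl)butanoate | COc1cc(C)cc([C@@](C(C)(C)C(=O)OCC)(C)B2OC(C)(C)C(C)(C)O2)c1OC | intermediate
9 | (3R)-3-(2,3-dimethoxy-5-methylphenyl)-2,2-dimethyl-3-(4,4,5,5-tetramethyl-1,3,2-dioxaborolan-2-yl)butan-1-ol | COc1cc(C)cc([C@@](C(C)(C)CO)(C)B2OC(C)(C)C(C)(C)O2)c1OC | intermediate
10 | 2-[(2S)-2-(2,3-dimethoxy-5-methylphenyl)-4-iodo-3,3-dimethylbutan-2-yl]-4,4,5,5-tetramethyl-1,3,2-dioxaborolane | COc1cc(C)cc([C@@](C(C)(C)CI)(C)B2OC(C)(C)C(C)(C)O2)c1OC | intermediate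
11 | lithium [(2S)-2-(2,3-dimethoxy-5-methylphenyl)-4-iodo-3,3-dimethylbutan-2-yl](ethenyl)(pinacolato)borate (not isolated) | [Li+].COc1cc(C)cc([C@@](C(C)(C)CI)(C)[B-]2(C=C)OC(C)(C)C(C)(C)O2)c1OC | intermediate
12 | 2-[(2S)-2-(2,3-dimethoxy-5-methylphenyl)-2,3,3-trimethylcyclopentyl]-4,4,5,5-tetramethyl-1,3,2-dioxaborolane (both C1 epimers) | COc1cc(C)cc([C@@]2(C)C(B3OC(C)(C)C(C)(C)O3)CCC2(C)C)c1OC | intermediate
13 | lithium [(2S)-2-(2,3-dimethoxy-5-methylphenyl)-2,3,3-trimethylcyclopentyl](phenyl)(pinacolato)borate (not isolated) | [Li+].COc1cc(C)cc([C@@]2(C)C([B-]3(c4ccccc4)OC(C)(C)C(C)(C)O3)CCC2(C)C)c1OC | intermediate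
14 | 1,2-dimethoxy-5-methyl-3-[(1S)-1,2,2-trimethylcyclopentyl]benzene | COc1cc(C)cc([C@@]2(C)CCCC2(C)C)c1OC | intermediate
15 | 3,4-dimethoxy-5-[(1S)-1,2,2-trimethylcyclopentyl]benzaldehyde | COc1cc(C=O)cc([C@@]2(C)CCCC2(C)C)c1OC | intermediate
16 | {3,4-dimethoxy-5-[(1S)-1,2,2-trimethylcyclopentyl]phenyl}methanol | COc1cc(CO)cc([C@@]2(C)CCCC2(C)C)c1OC | intermediate
17 | 1,2-dimethoxy-3-({3,4-dimethoxy-5-[(1S)-1,2,2-trimethylcyclopentyl]phenyl}methyl)-4-methyl-6-[(1S)-1,2,2-trimethylcyclopentyl]benzene | Cc1cc([C@@]2(C)CCCC2(C)C)c(OC)c(OC)c1Cc1cc(OC)c(OC)c([C@@]2(C)CCCC2(C)C)c1 | intermediate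
18 | 3-({3,4-dihydroxy-5-[(1S)-1,2,2-trimethylcyclopentyl]phenyl}methyl)-4-methyl-6-[(1S)-1,2,2-trimethylcyclopentyl]benzene-1,2-diol | Cc1cc([C@@]2(C)CCCC2(C)C)c(O)c(O)c1Cc1cc(O)c(O)c([C@@]2(C)CCCC2(C)C)c1 | target

**Step count**

Total steps: 13. Longest linear sequence: 13 (steps 1–13; both halves of the target come from intermediate 14).

**Steps most likely to fail, with fallbacks**

Step 8. The γ-iodo boronate complex may close to an arylcyclopropane by polar 1,3-elimination before the radical is formed, or the radical may close 5-exo on the inner vinyl carbon. The fallback uses known chemistry, sets out from ester 8 and comes back at 14. Zweifel olefination of 8 (CH2=CHLi, THF, −78 °C; I2; NaOMe) replaces boron by vinyl with retention and would give ethyl (3R)-3-(2,3-dimethoxy-5-methylphenyl)-2,2,3-trimethylpent-4-enoate F1. Reduction with i-Bu2AlH would give (3S)-3-(2,3-dimethoxy-5-methylphenyl)-2,2,3-trimethylpent-4-en-1-ol F2, and Dess–Martin periodinane would give (3R)-3-(2,3-dimethoxy-5-methylphenyl)-2,2,3-trimethylpent-4-enal F3. Intramolecular hydroacylation with [Rh(dppe)]ClO4 (monovalent rhodium) would close the ring to (3R)-3-(2,3-dimethoxy-5-methylphenyl)-2,2,3-trimethylcyclopentan-1-one F4, and Wolff–Kishner reduction (N2H4·H2O, KOH, diethylene glycol, 200 °C) would return 14.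

Step 5. The second enolate may fail to form next to the boron-bearing quaternary carbon, or the amide base may attack boron and cleave the C–B bond. The fallback builds the gem-dimethyl unit before boron; it sets out from aryl bromide 3 and comes back at alcohol 9. Bromine–lithium exchange (n-BuLi, THF, −78 °C) and acylation with methyl 3-[(tert-butyldimethylsilyl)oxy]-2,2-dimethylpropanoate would give 3-[(tert-butyldimethylsilyl)oxy]-1-(2,3-dimethoxy-5-methylphenyl)-2,2-dimethylpropan-1-one F5. Corey–Bakshi–Shibata reduction (oxazaborolidine enantiomer chosen for the (S)-carbinol, BH3·SMe2, THF) would give (1S)-3-[(tert-butyldimethylsilyl)oxy]-1-(2,3-dimethoxy-5-methylphenyl)-2,2-dimethylpropan-1-ol F6. N,N-Diisopropylcarbamoyl chloride (NaH, THF) would give (1S)-3-[(tert-butyldimethylsilyl)oxy]-1-(2,3-dimethoxy-5-methylphenyl)-2,2-dimethylpropyl N,N-diisopropylcarbamate F7. Lithiation–borylation (s-BuLi, TMEDA, Et2O, −78 °C; MeBpin; MgBr2·OEt2, MeOH, warm) puts boron where hydrogen was with retention and methyl where the carbamate was with inversion, and would give tert-butyl{[(3R)-3-(2,3-dimethoxy-5-methylphenyl)-2,2-dimethyl-3-(4,4,5,5-tetramethyl-1,3,2-dioxaborolan-2-yl)butyl]oxy}dimethylsilane F8. Cleavage of the silyl ether with n-Bu4NF would then give 9.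

Step 12. The benzylic alcohol may condense with itself, or the product may be benzylated again, so that the cross-coupling is not clean. The fallback fixes the site of union by a halogen; it sets out from 14 and comes back at 17. Bromination of 14 (NBS, MeCN, 0 °C) at the open position ortho to OMe would give 3-bromo-1,2-dimethoxy-4-methyl-6-[(1S)-1,2,2-trimethylcyclopentyl]benzene F9. Bromine–lithium exchange (n-BuLi, THF, −78 °C) and addition to aldehyde 15 would give {2,3-dimethoxy-6-methyl-4-[(1S)-1,2,2-trimethylcyclopentyl]phenyl}{3,4-dimethoxy-5-[(1S)-1,2,2-trimethylcyclopentyl]phenyl}methanol F10 (both carbinol epimers). Ionic hydrogenation (Et3SiH, CF3CO2H, CH2Cl2, 0 °C) would give 17.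

**Further compounds**

F1 | step 8 | ethyl (3R)-3-(2,3-dimethoxy-5-methylphenyl)-2,2,3-trimethylpent-4-enoate | COc1cc(C)cc([C@@](C(C)(C)C(=O)OCC)(C)C=C)c1OC
F2 | step 8 | (3S)-3-(2,3-dimethoxy-5-methylphenyl)-2,2,3-trimethylpent-4-en-1-ol | COc1cc(C)cc([C@@](C(C)(C)CO)(C)C=C)c1OC
F3 | step 8 | (3R)-3-(2,3-dimethoxy-5-methylphenyl)-2,2,3-trimethylpent-4-enal | COc1cc(C)cc([C@@](C(C)(C)C=O)(C)C=C)c1OC
F4 | step 8 | (3R)-3-(2,3-dimethoxy-5-methylphenyl)-2,2,3-trimethylcyclopentan-1-one | COc1cc(C)cc([C@@]2(C)CCC(=O)C2(C)C)c1OC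
F5 | step 5 | 3-[(tert-butyldimethylsilyl)oxy]-1-(2,3-dimethoxy-5-methylphenyl)-2,2-dimethylpropan-1-one | COc1cc(C)cc(C(=O)C(C)(C)CO[Si](C)(C)C(C)(C)C)c1OC
F6 | step 5 | (1S)-3-[(tert-butyldimethylsilyl)oxy]-1-(2,3-dimethoxy-5-methylphenyl)-2,2-dimethylpropan-1-ol | COc1cc(C)cc([C@H](C(C)(C)CO[Si](C)(C)C(C)(C)C)O)c1OC
F7 | step 5 | (1S)-3-[(tert-butyldimethylsilyl)oxy]-1-(2,3-dimethoxy-5-methylphenyl)-2,2-dimethylpropyl N,N-diisopropylcarbamate | COc1cc(C)cc([C@H](C(C)(C)CO[Si](C)(C)C(C)(C)C)OC(=O)N(C(C)C)C(C)C)c1OC
F8 | step 5 | tert-butyl{[(3R)-3-(2,3-dimethoxy-5-methylphenyl)-2,2-dimethyl-3-(4,4,5,5-tetramethyl-1,3,2-dioxaborolan-2-yl)butyl]oxy}dimethylsilane | COc1cc(C)cc([C@@](C(C)(C)CO[Si](C)(C)C(C)(C)C)(C)B2OC(C)(C)C(C)(C)O2)c1OC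
F9 | step 12 | 3-bromo-1,2-dimethoxy-4-methyl-6-[(1S)-1,2,2-trimethylcyclopentyl]benzene | COc1c(Br)c(C)cc([C@@]2(C)CCCC2(C)C)c1OC
F10 | step 12 | {2,3-dimethoxy-6-methyl-4-[(1S)-1,2,2-trimethylcyclopentyl]phenyl}{3,4-dimethoxy-5-[(1S)-1,2,2-trimethylcyclopentyl]phenyl}methanol | Cc1cc([C@@]2(C)CCCC2(C)C)c(OC)c(OC)c1C(O)c1cc(OC)c(OC)c([C@@]2(C)CCCC2(C)C)c1
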